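**Plan**
1. The target, 3,5,7,8-tetramethoxy-2-(2-methoxyphenyl)-4H-chromen-4-one, is cut in ring C at C2=C3 and C3–C4. C3 carries only a methoxy group and lies between the C4 carbonyl and C2, so it is the carbon of Ph3P=CHOMe; C4 is the carbonyl of a salicyloyl chloride and O1–C2 is its aryl 2-methoxybenzoate.
2. Further cuts are the ester C–O bond (2-methoxybenzoyl chloride), the C4–C4a bond (ortho-formylation of 2,3,5-trimethoxyphenol) and the C8 oxygen (aldehyde-to-phenol exchange in 2-hydroxy-4,6-dimethoxybenzaldehyde under benzyl protection).
3. Forward: ring A is bought and re-oxygenated (steps 1–4), the C4 carbon is added (step 5), ring B is attached as the ester (step 6), C4 is raised to the acid chloride (steps 7 and 8), and ring C is closed last in one flask (step 9).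
4. The target has no stereocentre and the only double bond formed is endocyclic, so no stereochemical control is needed.

Key step: step 9

Assumption: compounds 1, 8 and 12 are taken as commercial, and the crude acid chloride 11 is used directly after evaporation of the volatiles.

**Step 1**
Reactants: 1 2-hydroxy-4,6-dimethoxybenzaldehyde
Product: 2 2-(benzyloxy)-4,6-dimethoxybenzaldehyde
Conditions: BnBr, K2CO3, DMF, rt → 60 °C
Reagents that add atoms: benzyl bromide, BrCc1ccccc1
Why: Williamson etherification of the phenoxide with benzyl bromide is routine even for a hydrogen-bonded ortho-hydroxy aldehyde, and the benzyl ether masks this oxygen (the future O1) through the oxidation and methylation that follow.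

**Step 2**
Reactants: 2 2-(benzyloxy)-4,6-dimethoxybenzaldehyde
Product: 4 2-(benzyloxy)-4,6-dimethoxyphenol, via aryl formate 3 (not isolated)
Conditions: mCPBA, CH2Cl2, 0 °C → rt; then K2CO3 (cat.), MeOH, rt, under N2
Reagents that add atoms: 3-chloroperoxybenzoic acid (mCPBA), OOC(=O)c1cccc(Cl)c1
Why: In this Dakin-type Baeyer–Villiger oxidation the electron-rich 2,4,6-trioxygenated aryl group migrates in preference to hydride in the peracid adduct to give aryl formate 3, which mild methanolysis cleaves to the phenol without touching the benzyl or methyl ethers.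

**Step 3**
Reactants: 4 2-(benzyloxy)-4,6-dimethoxyphenol
Product: 5 1-(benzyloxy)-2,3,5-trimethoxybenzene
Conditions: MeI, K2CO3, DMF, rt
Reagents that add atoms: iodomethane, CI
Why: Williamson O-methylation of the flanked but acidic phenol should proceed cleanly and installs the methoxy group that becomes C8–OMe.

**Step 4**
Reactants: 5 1-(benzyloxy)-2,3,5-trimethoxybenzene
Product: 6 2,3,5-trimethoxyphenol
Conditions: H2 (1 atm), 10% Pd/C, EtOAc/MeOH, rt
Reagents that add atoms: none
Why: Catalytic hydrogenolysis over Pd/C cleaves only the benzylic C–O bond and frees the phenol, while the aryl methyl ethers are inert.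

**Step 5**
Reactants: 6 2,3,5-trimethoxyphenol
Product: 7 2-hydroxy-3,4,6-trimethoxybenzaldehyde
Conditions: MgCl2, Et3N, (CH2O)n, MeCN, reflux; aq. HCl work-up
Reagents that add atoms: paraformaldehyde (as formaldehyde), C=O
Why: In this magnesium-mediated ortho-formylation (Casnati–Skattebøl) the magnesium phenoxide delivers formaldehyde through a chelate to the single free ortho carbon and not to the para position, and a second formaldehyde oxidises the benzylic alkoxide by hydride transfer, so the carbon that becomes C4 is placed unambiguously.

**Step 6**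
Reactants: 7 2-hydroxy-3,4,6-trimethoxybenzaldehyde; 8 2-methoxybenzoyl chloride
Product: 9 2-formyl-3,5,6-trimethoxyphenyl 2-methoxybenzoate
Conditions: Et3N, DMAP (cat.), CH2Cl2, 0 °C → rt
Reagents that add atoms: none
Why: DMAP-catalysed O-acylation of a phenol by an acid chloride goes through an acylpyridinium ion that should overcome the hindrance and hydrogen bonding of the salicylaldehyde hydroxyl, and it sets up the O1–C2 ester.

**Step 7**
Reactants: 9 2-formyl-3,5,6-trimethoxyphenyl 2-methoxybenzoate
Product: 10 2-[(2-methoxybenzoyl)oxy]-3,4,6-trimethoxybenzoic acid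
Conditions: NaClO2, NaH2PO4, 2-methylbut-2-ene, t-BuOH/THF/H2O, 0 °C → rt
Reagents that add atoms: sodium chlorite, [Na+].[O-]Cl=O
Why: The Pinnick (Lindgren–Kraus) oxidation converts the aldehyde to the acid in a weakly acidic buffer that should leave the aryl ester intact, with 2-methylbut-2-ene trapping hypochlorous acid before it can chlorinate the electron-rich ring.

**Step 8**
Reactants: 10 2-[(2-methoxybenzoyl)oxy]-3,4,6-trimethoxybenzoic acid
Product: 11 2-(chlorocarbonyl)-3,5,6-trimethoxyphenyl 2-methoxybenzoate
Conditions: (COCl)2, DMF (cat.), CH2Cl2, 0 °C → rt; evaporate, use crude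
Reagents that add atoms: oxalyl chloride, O=C(Cl)C(=O)Cl
Why: Acid chloride formation with oxalyl chloride under DMF catalysis (Vilsmeier-type chloroiminium activation) runs at or below room temperature under anhydrous conditions that O-acylsalicylic acids tolerate.

**Step 9**
Reactants: 11 2-(chlorocarbonyl)-3,5,6-trimethoxyphenyl 2-methoxybenzoate; 12 (methoxymethyl)triphenylphosphonium chloride
Product: 16 3,5,7,8-tetramethoxy-2-(2-methoxyphenyl)-4H-chromen-4-one, via (methoxymethylene)triphenylphosphorane 13 (not isolated), via acylphosphonium chloride 14 (not isolated), via α-methoxy acyl ylide 15 (not isolated)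
Conditions: 12 (2.2 equiv), NaN(SiMe3)2 (2.1 equiv), THF, 0 °C; then 11, −78 °C → rt; then toluene, 90 °C
Reagents that add atoms: none
Why: Proposed new method: the nonstabilised ylide 13 should be C-acylated by the acid chloride at −78 °C to give phosphonium salt 14 (C3–C4), a second equivalent of 13 should deprotonate 14 (transylidation) to the α-methoxy acyl ylide 15, and on heating the ylide carbon should add to the neighbouring aryl ester carbonyl, the four-membered P–O adduct collapsing with loss of Ph3PO to give C2=C3. The closest known reaction type is the chromone synthesis in which an O-acylsalicylic acid derivative acylates a phosphorus ylide and the resulting (2-acyloxybenzoyl)methylenephosphorane undergoes intramolecular Wittig olefination of its ester carbonyl; what is new is the α-methoxy substituent, which makes the ylide carbon fully substituted. Ring C closes by a 6-exo-trig addition of the ylide carbon to the ester C=O, the two being held in a 1,5-relationship by the ortho-disubstituted benzene ring, followed by [2+2] cycloreversion. No stereocentre is formed and the geometry of the new enol ether double bond is fixed by the ring. The step needs chemoselectivity for the acid chloride over the aryl ester in the bimolecular acylation, which the far higher electrophilicity of the acid chloride at −78 °C and the slight deficit of NaN(SiMe3)2 (no free amide base) should secure. The methoxy group reduces the stabilisation of the acyl ylide, as in the isolable ylide Ph3P=C(OMe)CO2Me that still olefinates aldehydes, so attack on the activated phenolic ester is expected to be no harder than with the parent acyl ylide.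

**Compound list**
1 | 2-hydroxy-4,6-dimethoxybenzaldehyde | COc1cc(O)c(C=O)c(OC)c1 | starting material
2 | 2-(benzyloxy)-4,6-dimethoxybenzaldehyde | COc1cc(OCc2ccccc2)c(C=O)c(OC)c1 | intermediate
3 | 2-(benzyloxy)-4,6-dimethoxyphenyl formate | O=COc1c(OCc2ccccc2)cc(OC)cc1OC | intermediate
4 | 2-(benzyloxy)-4,6-dimethoxyphenol | COc1cc(OC)c(O)c(OCc2ccccc2)c1 | intermediate
5 | 1-(benzyloxy)-2,3,5-trimethoxybenzene | COc1cc(OC)c(OC)c(OCc2ccccc2)c1 | intermediate
6 | 2,3,5-trimethoxyphenol | COc1cc(O)c(OC)c(OC)c1 | intermediate
7 | 2-hydroxy-3,4,6-trimethoxybenzaldehyde | COc1cc(OC)c(C=O)c(O)c1OC | intermediate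
8 | 2-methoxybenzoyl chloride | COc1ccccc1C(=O)Cl | starting material
9 | 2-formyl-3,5,6-trimethoxyphenyl 2-methoxybenzoate | COc1ccccc1C(=O)Oc1c(OC)c(OC)cc(OC)c1C=O | intermediate
10 | 2-[(2-methoxybenzoyl)oxy]-3,4,6-trimethoxybenzoic acid | COc1ccccc1C(=O)Oc1c(OC)c(OC)cc(OC)c1C(=O)O | intermediate
11 | 2-(chlorocarbonyl)-3,5,6-trimethoxyphenyl 2-methoxybenzoate | COc1ccccc1C(=O)Oc1c(OC)c(OC)cc(OC)c1C(=O)Cl | intermediate
12 | (methoxymethyl)triphenylphosphonium chloride | COC[P+](c1ccccc1)(c1ccccc1)c1ccccc1.[Cl-] | starting material
13 | (methoxymethylene)triphenylphosphorane | COC=P(c1ccccc1)(c1ccccc1)c1ccccc1 | intermediate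
14 | {1-methoxy-2-[2-((2-methoxybenzoyl)oxy)-3,4,6-trimethoxyphenyl]-2-oxoethyl}triphenylphosphonium chloride (racemic) | COc1ccccc1C(=O)Oc1c(OC)c(OC)cc(OC)c1C(=O)C(OC)[P+](c1ccccc1)(c1ccccc1)c1ccccc1.[Cl-] | intermediate
15 | 2-[2-methoxy-2-(triphenylphosphoranylidene)acetyl]-3,5,6-trimethoxyphenyl 2-methoxybenzoate | COc1ccccc1C(=O)Oc1c(OC)c(OC)cc(OC)c1C(=O)C(OC)=P(c1ccccc1)(c1ccccc1)c1ccccc1 | intermediate
16 | 3,5,7,8-tetramethoxy-2-(2-methoxyphenyl)-4H-chromen-4-one | COc1ccccc1-c1oc2c(OC)c(OC)cc(OC)c2c(=O)c1OC | target

**Step count**
Total steps: 9. Longest linear sequence: 9 steps (from 1 to 16).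

**Steps most likely to fail**

Step 9. The fully substituted ylide carbon may fail to add to the hindered ortho-anisoyl ester carbonyl, or acyl transfer from the phenolic oxygen to the ylide oxygen may divert the intermediate before olefination. The fallback uses the known unsubstituted version and oxidises C3 afterwards. It sets out from acid chloride 11, which is treated with two equivalents of methylenetriphenylphosphorane (MePPh3Br, NaN(SiMe3)2, THF, −78 °C) to give 2-[(triphenylphosphoranylidene)acetyl]-3,5,6-trimethoxyphenyl 2-methoxybenzoate F1. Heating F1 in toluene should close ring C by the established intramolecular ester Wittig reaction to give 5,7,8-trimethoxy-2-(2-methoxyphenyl)-4H-chromen-4-one F2. Epoxidation of C2=C3 with dimethyldioxirane (acetone/CH2Cl2, 0 °C) should give racemic 2,3-epoxy-5,7,8-trimethoxy-2-(2-methoxyphenyl)chroman-4-one F3, which a trace of TsOH isomerises to 3-hydroxy-5,7,8-trimethoxy-2-(2-methoxyphenyl)-4H-chromen-4-one F4. Methylation of F4 (MeI, K2CO3, acetone) comes back to the route at 16.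

Step 8. HCl released during activation may cleave or shift the aroyl group, or the very electron-rich acid may undergo protodecarboxylation. The fallback changes the acyl donor: it sets out from acid 10, which is silylated (TBSCl, imidazole, DMF) to tert-butyldimethylsilyl 2-[(2-methoxybenzoyl)oxy]-3,4,6-trimethoxybenzoate F5. Silyl esters of O-acylsalicylic acids are known to acylate phosphorus ylides at the silyl ester carbonyl, and the displaced silanolate deprotonates the acylphosphonium ion. F5 and ylide 13 (THF, −78 °C → rt) should therefore give acyl ylide 15 directly, where the route is rejoined and cyclisation follows as in step 9.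

Step 7. Hypochlorous acid may chlorinate the one free position of the electron-rich ring, or the aryl ester may hydrolyse in the aqueous buffer. The fallback introduces the carboxyl at the acid oxidation level before acylation, so no oxidation is needed after ring B is attached. It sets out from phenol 6, whose sodium salt is carboxylated at the only free ortho position under Kolbe–Schmitt conditions (CO2 under pressure, about 130 °C) to give 2-hydroxy-3,4,6-trimethoxybenzoic acid F6. O-Aroylation of F6 with 8 in pyridine comes back to the route at acid 10.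

**Further compounds**
F1 | step 9 | 2-[(triphenylphosphoranylidene)acetyl]-3,5,6-trimethoxyphenyl 2-methoxybenzoate | COc1ccccc1C(=O)Oc1c(OC)c(OC)cc(OC)c1C(=O)C=P(c1ccccc1)(c1ccccc1)c1ccccc1
F2 | step 9 | 5,7,8-trimethoxy-2-(2-methoxyphenyl)-4H-chromen-4-one | COc1ccccc1-c1cc(=O)c2c(OC)cc(OC)c(OC)c2o1
F3 | step 9 | 2,3-epoxy-5,7,8-trimethoxy-2-(2-methoxyphenyl)chroman-4-one (racemic, cis-fused; one enantiomer drawn) | COc1ccccc1[C@]12O[C@H]1C(=O)c1c(OC)cc(OC)c(OC)c1O2
F4 | step 9 | 3-hydroxy-5,7,8-trimethoxy-2-(2-methoxyphenyl)-4H-chromen-4-one | COc1ccccc1-c1oc2c(OC)c(OC)cc(OC)c2c(=O)c1O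
F5 | step 8 | tert-butyldimethylsilyl 2-[(2-methoxybenzoyl)oxy]-3,4,6-trimethoxybenzoate | COc1ccccc1C(=O)Oc1c(OC)c(OC)cc(OC)c1C(=O)O[Si](C)(C)C(C)(C)C
F6 | step 7 | 2-hydroxy-3,4,6-trimethoxybenzoic acid | COc1cc(OC)c(C(=O)O)c(O)c1OC
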